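**Retrosynthetic overview**
1. The 1-oxo-10(14)-ene unit comes last, from the 1(10)E-alkene of the macrocycle by a singlet-oxygen ene reaction and dehydration. O13 is acetylated in the same flask.
2. Ring order: the ten-membered carbocycle is closed first, at C6–C7. A C7 alkenylchromium (from a Z enol triflate) adds to the C6 Z-enal, which is the same bond and polarity as the farnesyl-to-germacrene closure. The butenolide forms second, by O6→C12 lactonisation of the alkoxide in the same flask.
3. Acyclic chain: the C8–C9 bond and the 1(10)E-alkene come from a Carroll [3,3] shift with dimethyl acetonedicarboxylate. C13 comes from silyloxymethylation, and the alkene geometry from chelate-controlled triflation.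
4. The C2–C3 bond and 3S come from an Ipc2BCl aldol of methyl isopropenyl ketone with a Z-enal made from citraconic anhydride, whose ring fixes 4Z. An Evans–Tishchenko step installs 3-OAc and the C1 carbinol needed for the [3,3] shift.

Assumption: the SMILES is read as (3S,6R,4Z)-3,13-diacetoxy-1-oxogermacra-4,7(11),10(14)-trien-12,6-olide (germacrane numbering is used for positions), and the oxazoline sulfonamide ligand of step 11 is taken to be the enantiomer that directs Si-face attack on the aldehyde (the sense is checked in the first run).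

**Step 1**
Reactants: 1 citraconic anhydride
Product: 2 (Z)-2-methylbut-2-ene-1,4-diol
Conditions: LiAlH4, Et2O, 0 °C to rt; H2O, 15% NaOH work-up
Reagents that add atoms: none
Why: Hydride reduction of a cyclic anhydride to the diol, in which the cis-locked ring of 1 hands on the 4Z geometry of the target.

**Step 2**
Reactants: 2 (Z)-2-methylbut-2-ene-1,4-diol
Product: 3 (Z)-4-(tert-butyldimethylsilyloxy)-2-methylbut-2-en-1-ol
Conditions: TBSCl (1.0 equiv), imidazole, CH2Cl2, −20 °C
Reagents that add atoms: tert-butyldimethylsilyl chloride, CC(C)(C)[Si](C)(C)Cl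
Why: Sterically controlled monosilylation, in which the CH2OH next to the vinylic CH (future C6) reacts faster than the one next to the methyl-bearing carbon, and the regioisomer and bis-ether are recycled by desilylation.

**Step 3**
Reactants: 3 (Z)-4-(tert-butyldimethylsilyloxy)-2-methylbut-2-en-1-ol
Product: 4 (Z)-4-(tert-butyldimethylsilyloxy)-2-methylbut-2-enal
Conditions: MnO2, CH2Cl2, rt; used at once
Reagents that add atoms: none
Why: Neutral MnO2 allylic oxidation, which takes Z-allylic alcohols to Z-enals without isomerisation (as in nerol to neral).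

**Step 4**
Reactants: 4 (Z)-4-(tert-butyldimethylsilyloxy)-2-methylbut-2-enal; 5 3-methylbut-3-en-2-one
Product: 8 (5S,6Z)-8-(tert-butyldimethylsilyloxy)-5-hydroxy-2,6-dimethylocta-1,6-dien-3-one, via diisopinocampheylboron dienolate 6 (not isolated), via boron aldolate 7 (not isolated)
Conditions: 5, (+)-Ipc2BCl, Et3N, Et2O, 0 °C; 4, −78 to −20 °C; H2O2, MeOH, pH 7 buffer, 0 °C
Reagents that add atoms: none
Why: Reagent-controlled boron aldol of a methyl ketone (Paterson aldol), in which the (+)-isopinocampheyl ligands shield one aldehyde face in the cyclic transition state and set 3S (about 80–90% ee expected, the residual enantiomer becoming a separable diastereomer in step 11), while the cold neutral medium keeps the Z-enal intact.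

**Step 5**
Reactants: 8 (5S,6Z)-8-(tert-butyldimethylsilyloxy)-5-hydroxy-2,6-dimethylocta-1,6-dien-3-one
Product: 10 (3S,5S,6Z)-8-(tert-butyldimethylsilyloxy)-3-hydroxy-2,6-dimethylocta-1,6-dien-5-yl acetate, via acetaldehyde hemiacetal 9 (not isolated)
Conditions: SmI2 (0.3 equiv), MeCHO (10 equiv), THF, −10 °C
Reagents that add atoms: acetaldehyde, CC=O
Why: Evans–Tishchenko reduction, in which the trivalent samarium alkoxide of 9 delivers hydride intramolecularly (1,2) to the C1 ketone, so that one operation puts the target acetate on O3 and gives the 1,3-anti allylic alcohol, whose C1 configuration is erased in step 6.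

**Step 6**
Reactants: 10 (3S,5S,6Z)-8-(tert-butyldimethylsilyloxy)-3-hydroxy-2,6-dimethylocta-1,6-dien-5-yl acetate; 11 dimethyl 3-oxopentanedioate
Product: 14 methyl (6E,9S,10Z)-9-acetoxy-12-(tert-butyldimethylsilyloxy)-6,10-dimethyl-3-oxododeca-6,10-dienoate, via mixed allyl methyl 3-oxoglutarate 12 (not isolated), via β-keto acid 13 (not isolated)
Conditions: 11 (4 equiv), xylenes, 140 °C, 4 Å sieves (MeOH removal)
Reagents that add atoms: none
Why: Carroll rearrangement, in which thermal acylketene transesterification gives 12, its enol undergoes a chair [3,3] shift with the C2 chain equatorial (forming the C8–C9 bond and the E-1(10) alkene), and 13 loses CO2 under neutral conditions that the acetate and silyl ether survive.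

**Step 7**
Reactants: 14 methyl (6E,9S,10Z)-9-acetoxy-12-(tert-butyldimethylsilyloxy)-6,10-dimethyl-3-oxododeca-6,10-dienoate
Product: 16 methyl (6E,9S,10Z)-9-acetoxy-12-(tert-butyldimethylsilyloxy)-6,10-dimethyl-3-oxo-2-(triisopropylsilyloxymethyl)dodeca-6,10-dienoate (C2 epimers), via trimethylsilyl enol ether 15 (not isolated)
Conditions: TMSCl, Et3N, hexane–CH2Cl2, rt, filter and concentrate; (iPr3SiO)CH2Cl, ZnBr2 (10 mol %), CH2Cl2, 0 °C
Reagents that add atoms: (triisopropylsiloxy)methyl chloride, CC(C)[Si](OCCl)(C(C)C)C(C)C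
Why: Mukaiyama-type SN1 alkylation of a silyl enol ether by an α-chloro ether, in which the silyl enol ether route makes the O-silyl oxocarbenium ion attack at carbon (C11) rather than at oxygen, and the new C11 centre is unselective and is erased in step 8.

**Step 8**
Reactants: 16 methyl (6E,9S,10Z)-9-acetoxy-12-(tert-butyldimethylsilyloxy)-6,10-dimethyl-3-oxo-2-(triisopropylsilyloxymethyl)dodeca-6,10-dienoate
Product: 17 methyl (2Z,6E,9S,10Z)-9-acetoxy-12-(tert-butyldimethylsilyloxy)-6,10-dimethyl-3-(trifluoromethylsulfonyloxy)-2-(triisopropylsilyloxymethyl)dodeca-2,6,10-trienoate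
Conditions: LiOTf, Et3N, Tf2O, CH2Cl2, −78 to 0 °C
Reagents that add atoms: triflic anhydride, O=S(=O)(OS(=O)(=O)C(F)(F)F)C(F)(F)F
Why: Chelation-controlled enol triflation, in which the lithium-chelated U-shaped enolate holds O7 cis to the ester so that O-sulfonylation gives the Z enol triflate (C7–OTf cis to C12) needed for the later lactonisation.

**Step 9**
Reactants: 17 the bis-silyl enol triflate
Product: 18 methyl (2Z,6E,9S,10Z)-9-acetoxy-12-hydroxy-2-(hydroxymethyl)-6,10-dimethyl-3-(trifluoromethylsulfonyloxy)dodeca-2,6,10-trienoate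
Conditions: HF·pyridine, pyridine, THF, 0 °C to rt
Reagents that add atoms: none
Why: Fluoride cleavage of both silyl ethers under mildly acidic conditions that spare the enol triflate, allylic acetate and ester and avoid base-induced acetyl migration.

**Step 10**
Reactants: 18 the diol enol triflate
Product: 19 methyl (2Z,6E,9S,10Z)-9-acetoxy-2-(hydroxymethyl)-6,10-dimethyl-12-oxo-3-(trifluoromethylsulfonyloxy)dodeca-2,6,10-trienoate
Conditions: MnO2, CH2Cl2, rt, monitored
Reagents that add atoms: none
Why: Chemoselective MnO2 allylic oxidation, in which the electron-rich neryl-type C6 alcohol reacts far faster than the C13 alcohol on the acceptor-substituted alkene, and because O3 is acetylated the Z-γ-oxy enal cannot collapse to a lactol or furan.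

**Step 11 (key step)**
Reactants: 19 the enal enol triflate
Product: 21 (3S,6R,1(10)E,4Z)-3-acetoxy-13-hydroxygermacra-1(10),4,7(11)-trien-12,6-olide, via macrocyclic γ-hydroxy ester 20 (not isolated)
Conditions: CrCl2 (10 equiv), NiCl2 (0.1 equiv), N-[2-(4-tert-butyl-4,5-dihydrooxazol-2-yl)-6-methylphenyl]methanesulfonamide (11 equiv, of the handedness required for 6R), Et3N (11 equiv), THF, rt, syringe-pump addition of 19 to 2 mM; aq. ethylenediamine work-up
Reagents that add atoms: none
Why: Proposed new method: zerovalent nickel inserts into the activated C7–OTf bond, transmetallation gives an ester-chelated tetrasubstituted alkenylchromium that adds 1,2 to the s-trans Z-enal at high dilution and closes the ten-membered ring at C6–C7, the sulfonamide-bound trivalent chromium directs Si-face attack to set 6R, and the alkoxide held cis to CO2Me lactonises at once, the closest known chemistry being Nozaki–Hiyama–Kishi macrocyclisations of haloalkene aldehydes to ten-membered rings and couplings of β-iodoacrylates with aldehydes that give butenolides directly.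

**Step 12**
Reactants: 21 the hydroxy lactone
Product: 25 (3S,6R,4Z)-3,13-diacetoxy-1-oxogermacra-4,7(11),10(14)-trien-12,6-olide (CNP0272505.1), via 3,13-diacetate 22 (not isolated), via allylic hydroperoxide 23 (not isolated), via allylic peracetate 24 (not isolated)
Conditions: Ac2O, pyridine, DMAP (5 mol %), tetraphenylporphyrin (1 mol %), O2, visible light, CH2Cl2, 0 °C
Reagents that add atoms: acetic anhydride, CC(=O)OC(C)=O; dioxygen, O=O
Why: One-pot acetylation, Schenck ene reaction and Kornblum–DeLaMare-type dehydration, in which singlet oxygen attacks only the electron-rich 1(10)-alkene (the 4,5-alkene is flanked by two acyloxy groups and the butenolide is electron-poor), abstracts H from C14 on the more crowded side while the C2–H bonds are deactivated by the adjacent C3 acetate (as in costunolide to peroxycostunolide), and the C1 peracetate eliminates to the enone without touching C3 or C6.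

**Compound list**
1 | citraconic anhydride | CC1=CC(=O)OC1=O | starting material
2 | (Z)-2-methylbut-2-ene-1,4-diol | OC/C=C(C)\CO | intermediate
3 | (Z)-4-(TBSO)-2-methylbut-2-en-1-ol | OC/C(C)=C\CO[Si](C)(C)C(C)(C)C | intermediate
4 | (Z)-4-(TBSO)-2-methylbut-2-enal | O=C/C(C)=C\CO[Si](C)(C)C(C)(C)C | intermediate
5 | 3-methylbut-3-en-2-one | CC(=O)C(C)=C | starting material
6 | diisopinocampheylboron dienolate of 5 | C=C(C)C(=C)OB([C@H]1C[C@H]2C[C@@H]([C@@H]1C)C2(C)C)[C@H]1C[C@H]2C[C@@H]([C@@H]1C)C2(C)C | intermediate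
7 | boron aldolate | C=C(C)C(=O)C[C@H](OB([C@H]1C[C@H]2C[C@@H]([C@@H]1C)C2(C)C)[C@H]1C[C@H]2C[C@@H]([C@@H]1C)C2(C)C)/C(C)=C\CO[Si](C)(C)C(C)(C)C | intermediate
8 | (S)-β-hydroxy enone | C=C(C)C(=O)C[C@H](O)/C(C)=C\CO[Si](C)(C)C(C)(C)C | intermediate
9 | acetaldehyde hemiacetal of 8 | C=C(C)C(=O)C[C@H](OC(C)O)/C(C)=C\CO[Si](C)(C)C(C)(C)C | intermediate
10 | anti-1,3-diol 3-O-monoacetate | C=C(C)[C@@H](O)C[C@H](OC(C)=O)/C(C)=C\CO[Si](C)(C)C(C)(C)C | intermediate
11 | dimethyl 3-oxopentanedioate | COC(=O)CC(=O)CC(=O)OC | starting material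
12 | mixed allyl methyl 3-oxoglutarate | COC(=O)CC(=O)CC(=O)O[C@@H](C[C@H](OC(C)=O)/C(C)=C\CO[Si](C)(C)C(C)(C)C)C(C)=C | intermediate
13 | β-keto acid after the [3,3] shift | COC(=O)CC(=O)C(C(=O)O)C/C(C)=C/C[C@H](OC(C)=O)/C(C)=C\CO[Si](C)(C)C(C)(C)C | intermediate
14 | β-keto ester | COC(=O)CC(=O)CC/C(C)=C/C[C@H](OC(C)=O)/C(C)=C\CO[Si](C)(C)C(C)(C)C | intermediate
15 | trimethylsilyl enol ether of 14 | COC(=O)C=C(O[Si](C)(C)C)CC/C(C)=C/C[C@H](OC(C)=O)/C(C)=C\CO[Si](C)(C)C(C)(C)C | intermediate
16 | α-(TIPSO-methyl) β-keto ester | COC(=O)C(CO[Si](C(C)C)(C(C)C)C(C)C)C(=O)CC/C(C)=C/C[C@H](OC(C)=O)/C(C)=C\CO[Si](C)(C)C(C)(C)C | intermediate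
17 | Z enol triflate, bis-silyl ether | COC(=O)/C(CO[Si](C(C)C)(C(C)C)C(C)C)=C(\OS(=O)(=O)C(F)(F)F)CC/C(C)=C/C[C@H](OC(C)=O)/C(C)=C\CO[Si](C)(C)C(C)(C)C | intermediate
18 | diol enol triflate | COC(=O)/C(CO)=C(\OS(=O)(=O)C(F)(F)F)CC/C(C)=C/C[C@H](OC(C)=O)/C(C)=C\CO | intermediate
19 | Z-enal enol triflate | COC(=O)/C(CO)=C(\OS(=O)(=O)C(F)(F)F)CC/C(C)=C/C[C@H](OC(C)=O)/C(C)=C\C=O | intermediate
20 | macrocyclic γ-hydroxy ester | C/C1=C\C[C@H](OC(C)=O)/C(C)=C\[C@@H](O)/C(CC1)=C(/CO)C(=O)OC | intermediate
21 | 3-acetoxy-13-hydroxy-1(10),4,7(11)-trien-12,6-olide | C/C1=C\C[C@H](OC(C)=O)/C(C)=C\[C@H]2OC(=O)C(CO)=C2CC1 | intermediate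
22 | 3,13-diacetate | C/C1=C\C[C@H](OC(C)=O)/C(C)=C\[C@H]2OC(=O)C(COC(C)=O)=C2CC1 | intermediate
23 | 1-hydroperoxy-10(14)-ene (C1 not assigned) | C=C1CCC2=C(COC(C)=O)C(=O)O[C@@H]2/C=C(/C)[C@@H](OC(C)=O)CC1OO | intermediate
24 | C1 peracetate (C1 not assigned) | C=C1CCC2=C(COC(C)=O)C(=O)O[C@@H]2/C=C(/C)[C@@H](OC(C)=O)CC1OOC(C)=O | intermediate
25 | CNP0272505.1 | C=C1CCC2=C(COC(C)=O)C(=O)O[C@@H]2/C=C(/C)[C@@H](OC(C)=O)CC1=O | target

**Totals:** 12 steps in all. The longest linear sequence is 12 steps, from citraconic anhydride.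

**Steps most likely to fail**

Step 11 is the largest risk. The alkenylchromium is tetrasubstituted, the ring is strained, divalent chromium may reductively cleave the γ-acetate of the enal, and the macrocyclic transition state may override the ligand. A simple A(1,3)-strain model with an s-trans enal actually favours the 3,6-cis (6S) epimer. The fallback sets out from 19 and comes back at 21, and it sets C6 by protonation instead of by C–C bond formation. The ring is closed without ligand (CrCl2, NiCl2, DMF) and any C6 ratio is accepted, including the 6-epi lactone F1. The mixture is treated with TBSOTf and Et3N to give the planar macrocyclic 2-silyloxyfuran F2. HF·pyridine at low temperature then desilylates F2 and protonates C6. Lactone 21 is separated and F1 is returned to the cycle.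

Step 7 is the second risk. O-alkylation, double alkylation or loss of silanolate to the α-methylene keto ester can each compete. The fallback sets out from 14 and comes back at 18, and it brings in C13 at the formyl oxidation level. Dimethylformamide dimethyl acetal gives, with unambiguous C–C bond formation, the enaminone F3. Treatment with Tf2O and then aqueous NaHCO3 gives the α-formyl enol triflate F4. Reduction with NaBH4 and CeCl3 gives the 13-hydroxy enol triflate F5, and the Z isomer is separated at this stage. HF·pyridine then removes the C6 silyl group to reach 18.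

Step 12 is the third risk. Tertiary C10 hydroperoxide may form, and pyridine or DMAP may eliminate the 3-acetate β to the new ketone. The fallback sets out from 21 and comes back at 25, and it replaces the ene reaction by epoxide chemistry under non-basic conditions. Compound 21 is acetylated and 22 is isolated. mCPBA epoxidises the most electron-rich alkene to give the 1(10)-epoxide F6. Cp2TiCl (from Cp2TiCl2 and Mn; trivalent titanium) opens F6 to the C10 radical, and β-hydrogen loss gives the 1-hydroxy-10(14)-ene F7. Dess–Martin periodinane then oxidises F7 to 25.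

**Further compounds**
F1 | step 11 | (3S,6S)-6-epi-3-acetoxy-13-hydroxygermacra-1(10),4,7(11)-trien-12,6-olide | C/C1=C\C[C@H](OC(C)=O)/C(C)=C\[C@@H]2OC(=O)C(CO)=C2CC1
F2 | step 11 | macrocyclic 2-(TBSO)-3-(TBSO-methyl)furan | C/C1=C\C[C@H](OC(C)=O)/C(C)=C\c2oc(O[Si](C)(C)C(C)(C)C)c(CO[Si](C)(C)C(C)(C)C)c2CC1
F3 | step 7 | 2-(dimethylaminomethylene) β-keto ester | COC(=O)C(=CN(C)C)C(=O)CC/C(C)=C/C[C@H](OC(C)=O)/C(C)=C\CO[Si](C)(C)C(C)(C)C
F4 | step 7 | α-formyl Z enol triflate | COC(=O)/C(C=O)=C(\OS(=O)(=O)C(F)(F)F)CC/C(C)=C/C[C@H](OC(C)=O)/C(C)=C\CO[Si](C)(C)C(C)(C)C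
F5 | step 7 | 13-hydroxy Z enol triflate, C6 TBS ether | COC(=O)/C(CO)=C(\OS(=O)(=O)C(F)(F)F)CC/C(C)=C/C[C@H](OC(C)=O)/C(C)=C\CO[Si](C)(C)C(C)(C)C
F6 | step 12 | 1(10)-epoxide of 22 (epoxide face not assigned) | CC12CCC3=C(COC(C)=O)C(=O)O[C@@H]3/C=C(/C)[C@@H](OC(C)=O)CC1O2
F7 | step 12 | 3,13-diacetoxy-1-hydroxygermacra-4,7(11),10(14)-trien-12,6-olide (C1 not assigned) | C=C1CCC2=C(COC(C)=O)C(=O)O[C@@H]2/C=C(/C)[C@@H](OC(C)=O)CC1O
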